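**Retrosynthetic overview**
1. Target 13 ⇐ aldehyde 12 by chemoselective NaBH4 reduction; 12 ⇐ aryl 1,1-dimethylallyl ether 10 by aromatic Claisen rearrangement, which can place prenyl only at C5.
2. Key strategy: ring A is not bought as an arene. Phenol 9 ⇐ cyclohexenone 8 by dehydrogenative aromatisation, so the hindered diaryl ether C–O bond is made before ring A is aromatic.
3. 8 ⇐ vinylogous acid chloride 7 + salicylaldehyde 3 by metal-free addition–elimination (no Ullmann or SNAr aryl–O coupling).
4. 7 ⇐ 5-methylcyclohexane-1,3-dione 4 (C-methoxycarbonylation, then chlorination); 3 ⇐ 2,4-dimethoxyphenol 1 (ortho-formylation).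
5. Ring order: ring B is aromatic from the start (from 1); the ring A carbocycle comes from 4 and becomes aromatic in step 5; no ring-closing step is needed.

Assumption: the target has no stereocentre and no stereogenic double bond, so it is achiral and "single enantiomer" needs no stereocontrol. Chiral intermediates 5, 7, 8 and 11 are racemic and lose their stereocentre on aromatisation.

**Route**

Step 1
Reactants: 1 2,4-dimethoxyphenol
Product: 3 2-hydroxy-3,5-dimethoxybenzaldehyde, via 2-(hydroxymethyl)-4,6-dimethoxyphenol 2 (not isolated)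
Conditions: MgCl2 (1.5 equiv), Et3N (3.75 equiv), (CH2O)n (6.75 equiv), MeCN, reflux; aq. HCl work-up
Reagents that add atoms: paraformaldehyde (as formaldehyde), C=O
Why: Casnati–Skattebøl ortho-formylation: the Mg phenoxide delivers CH2O only to the one free ortho carbon, and the Mg salicyl alkoxide 2 is oxidised by a second CH2O (Oppenauer-type hydride transfer).

Step 2
Reactants: 4 5-methylcyclohexane-1,3-dione
Product: 6 methyl 2-hydroxy-4-methyl-6-oxocyclohex-1-ene-1-carboxylate, via enol methyl carbonate 5 (not isolated)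
Conditions: ClCO2Me (1.05 equiv), Et3N (2.2 equiv), CH2Cl2, 0 °C; then DMAP (0.3 equiv), rt, 16 h; 1 M HCl work-up
Reagents that add atoms: methyl chloroformate, COC(=O)Cl
Why: O-acylation gives enol carbonate 5, and DMAP-mediated O→C methoxycarbonyl transfer (Steglich-type rearrangement, as in the enol ester → 2-acyl-1,3-dione isomerisation) is driven to C2 by formation of the strongly acidic, chelated β-tricarbonyl as its ammonium salt.

Step 3
Reactants: 6 methyl 2-hydroxy-4-methyl-6-oxocyclohex-1-ene-1-carboxylate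
Product: 7 methyl 2-chloro-4-methyl-6-oxocyclohex-1-ene-1-carboxylate (racemic)
Conditions: (COCl)2 (1.5 equiv), DMF (cat.), CH2Cl2, 0 °C → rt
Reagents that add atoms: oxalyl chloride, ClC(=O)C(=O)Cl
Why: Vilsmeier-type activation of the vinylogous acid followed by chloride addition–elimination gives the vinylogous acid chloride; the two carbonyls of 6 are equivalent, so only one regioisomer can form.

Step 4
Reactants: 7 methyl 2-chloro-4-methyl-6-oxocyclohex-1-ene-1-carboxylate; 3 2-hydroxy-3,5-dimethoxybenzaldehyde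
Product: 8 methyl 2-(2-formyl-4,6-dimethoxyphenoxy)-4-methyl-6-oxocyclohex-1-ene-1-carboxylate (racemic)
Conditions: K2CO3 (1.5 equiv), dry MeCN, 0 °C → rt
Reagents that add atoms: none
Why: Addition–elimination (nucleophilic vinylic substitution) of the phenoxide of 3 at the doubly activated β-carbon of 7 forms the hindered aryl–O–C bond without a metal, because that carbon is a vinylogous acyl chloride and not yet part of an arene.

Step 5
Reactants: 8 methyl 2-(2-formyl-4,6-dimethoxyphenoxy)-4-methyl-6-oxocyclohex-1-ene-1-carboxylate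
Product: 9 methyl 2-(2-formyl-4,6-dimethoxyphenoxy)-6-hydroxy-4-methylbenzoate
Conditions: DDQ (1.3 equiv), 1,4-dioxane, 90 °C
Reagents that add atoms: none
Why: DDQ dehydrogenation of the readily enolised vinylogous β-keto ester (hydride abstraction from C4 of the dienol, then loss of H+ from C5) aromatises ring A and unveils the ester-chelated phenol; the aldehyde and aryl methyl ethers are inert to DDQ.

Step 6
Reactants: 9 methyl 2-(2-formyl-4,6-dimethoxyphenoxy)-6-hydroxy-4-methylbenzoate
Product: 10 methyl 2-(2-formyl-4,6-dimethoxyphenoxy)-4-methyl-6-[(2-methylbut-3-en-2-yl)oxy]benzoate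
Conditions: methyl 2-methylbut-3-en-2-yl carbonate (1.5 equiv), Pd(PPh3)4 (3 mol %), THF, 0 °C, stopped before branched → linear equilibration
Reagents that add atoms: methyl 2-methylbut-3-en-2-yl carbonate, COC(=O)OC(C)(C)C=C
Why: Tsuji–Trost O-allylation in which the phenoxide attacks the more substituted terminus of the 1,1-dimethyl-π-allyl-Pd complex under kinetic control, giving the tertiary (reverse-prenyl) aryl ether.

Step 7
Reactants: 10 methyl 2-(2-formyl-4,6-dimethoxyphenoxy)-4-methyl-6-[(2-methylbut-3-en-2-yl)oxy]benzoate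
Product: 12 methyl 2-(2-formyl-4,6-dimethoxyphenoxy)-6-hydroxy-4-methyl-5-(3-methylbut-2-en-1-yl)benzoate, via ortho-dienone 11 (not isolated)
Conditions: PhMe, 120 °C, sealed tube
Reagents that add atoms: none
Why: Aromatic Claisen [3,3] rearrangement delivers the allyl unit with inversion (giving the normal prenyl group) to C5, the only ortho carbon bearing H, and dienone 11 tautomerises to the chelated phenol, so no C3 isomer can arise.

Step 8
Reactants: 12 methyl 2-(2-formyl-4,6-dimethoxyphenoxy)-6-hydroxy-4-methyl-5-(3-methylbut-2-en-1-yl)benzoate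
Product: 13 methyl 2-[2-(hydroxymethyl)-4,6-dimethoxyphenoxy]-6-hydroxy-4-methyl-5-(3-methylbut-2-en-1-yl)benzoate (target)
Conditions: NaBH4 (1 equiv), MeOH/THF, 0 °C; aq. NH4Cl
Reagents that add atoms: none
Why: Chemoselective NaBH4 reduction of the aryl aldehyde; the hindered, phenol-chelated methyl ester, the diaryl ether and the trisubstituted alkene do not react.

**Compound list**
1 | 2,4-dimethoxyphenol | COc1ccc(O)c(OC)c1 | starting material
2 | 2-(hydroxymethyl)-4,6-dimethoxyphenol (present as its Mg salt) | OCc1cc(OC)cc(OC)c1O | intermediate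
3 | 2-hydroxy-3,5-dimethoxybenzaldehyde | O=Cc1cc(OC)cc(OC)c1O | intermediate
4 | 5-methylcyclohexane-1,3-dione | CC1CC(=O)CC(=O)C1 | starting material
5 | methyl (5-methyl-3-oxocyclohex-1-en-1-yl) carbonate (racemic) | COC(=O)OC1=CC(=O)CC(C)C1 | intermediate
6 | methyl 2-hydroxy-4-methyl-6-oxocyclohex-1-ene-1-carboxylate | COC(=O)C1=C(O)CC(C)CC1=O | intermediate
7 | methyl 2-chloro-4-methyl-6-oxocyclohex-1-ene-1-carboxylate (racemic) | COC(=O)C1=C(Cl)CC(C)CC1=O | intermediate
8 | methyl 2-(2-formyl-4,6-dimethoxyphenoxy)-4-methyl-6-oxocyclohex-1-ene-1-carboxylate (racemic) | COC(=O)C1=C(Oc2c(C=O)cc(OC)cc2OC)CC(C)CC1=O | intermediate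
9 | methyl 2-(2-formyl-4,6-dimethoxyphenoxy)-6-hydroxy-4-methylbenzoate | COC(=O)c1c(Oc2c(C=O)cc(OC)cc2OC)cc(C)cc1O | intermediate
10 | methyl 2-(2-formyl-4,6-dimethoxyphenoxy)-4-methyl-6-[(2-methylbut-3-en-2-yl)oxy]benzoate | COC(=O)c1c(Oc2c(C=O)cc(OC)cc2OC)cc(C)cc1OC(C)(C)C=C | intermediate
11 | methyl 2-(2-formyl-4,6-dimethoxyphenoxy)-4-methyl-5-(3-methylbut-2-en-1-yl)-6-oxocyclohexa-1,3-diene-1-carboxylate (racemic) | COC(=O)C1=C(Oc2c(C=O)cc(OC)cc2OC)C=C(C)C(CC=C(C)C)C1=O | intermediate
12 | methyl 2-(2-formyl-4,6-dimethoxyphenoxy)-6-hydroxy-4-methyl-5-(3-methylbut-2-en-1-yl)benzoate | COC(=O)c1c(Oc2c(C=O)cc(OC)cc2OC)cc(C)c(CC=C(C)C)c1O | intermediate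
13 | methyl 2-[2-(hydroxymethyl)-4,6-dimethoxyphenoxy]-6-hydroxy-4-methyl-5-(3-methylbut-2-en-1-yl)benzoate | COC(=O)c1c(Oc2c(CO)cc(OC)cc2OC)cc(C)c(CC=C(C)C)c1O | target

**Totals**
Total steps: 8. Longest linear sequence: 7 (steps 2 to 8, from 4); step 1 is the one-step side branch.

**Three steps most likely to fail**

Step 2 (C- versus O-methoxycarbonylation; the enol carbonate may not rearrange cleanly). The fallback sets out from 4 and comes back to the route at 8, so 6 and 7 are not needed. Compound 4 is treated with oxalyl chloride (cat. DMF, CH2Cl2) to give racemic 3-chloro-5-methylcyclohex-2-en-1-one F1. Addition–elimination with 3 (K2CO3, DMF, 60 °C) gives 3-(2-formyl-4,6-dimethoxyphenoxy)-5-methylcyclohex-2-en-1-one F2. The nucleophilic α-carbon of this vinylogous ester is iodinated (NIS, CH2Cl2, 0 °C → rt) to 3-(2-formyl-4,6-dimethoxyphenoxy)-2-iodo-5-methylcyclohex-2-en-1-one F3. Pd-catalysed methoxycarbonylation (Pd(OAc)2/dppf, CO 1 atm, MeOH, Et3N, DMF, 60 °C) then installs the ester and gives 8.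

Step 5 (DDQ may be sluggish on this electron-poor enone, or the vinylogous carbonate may hydrolyse). The fallback sets out from 8 and comes back at 9 by a polar halogenation–dehydrohalogenation instead of hydride abstraction. With DBU (2.5 equiv) and BrCCl3 (1.2 equiv) in CH2Cl2 at 0 °C, the extended dienolate formed by γ-deprotonation at C3 is brominated at C1 to give methyl 1-bromo-2-(2-formyl-4,6-dimethoxyphenoxy)-4-methyl-6-oxocyclohex-2-ene-1-carboxylate F4, which is not isolated. DBU-induced 1,4-elimination of HBr and tautomerisation give 9.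

Step 6 (branched versus linear O-allylation; the linear prenyl ether would give the wrong Claisen product). The fallback sets out from 9 and comes back at 10. Cu-catalysed propargylic etherification (3-chloro-3-methylbut-1-yne, CuCl2·2H2O 1 mol %, DBU, MeCN, 0 °C) gives methyl 2-(2-formyl-4,6-dimethoxyphenoxy)-4-methyl-6-[(2-methylbut-3-yn-2-yl)oxy]benzoate F5, where no linear isomer is possible. Lindlar semi-hydrogenation (H2, Pd/CaCO3–Pb, quinoline, EtOAc; the aldehyde is untouched) gives 10.

**Further compounds**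
F1 | step 2 | 3-chloro-5-methylcyclohex-2-en-1-one (racemic) | CC1CC(Cl)=CC(=O)C1
F2 | step 2 | 3-(2-formyl-4,6-dimethoxyphenoxy)-5-methylcyclohex-2-en-1-one (racemic) | CC1CC(Oc2c(C=O)cc(OC)cc2OC)=CC(=O)C1
F3 | step 2 | 3-(2-formyl-4,6-dimethoxyphenoxy)-2-iodo-5-methylcyclohex-2-en-1-one (racemic) | CC1CC(Oc2c(C=O)cc(OC)cc2OC)=C(I)C(=O)C1
F4 | step 5 | methyl 1-bromo-2-(2-formyl-4,6-dimethoxyphenoxy)-4-methyl-6-oxocyclohex-2-ene-1-carboxylate (diastereomer mixture, racemic) | COC(=O)C1(Br)C(Oc2c(C=O)cc(OC)cc2OC)=CC(C)CC1=O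
F5 | step 6 | methyl 2-(2-formyl-4,6-dimethoxyphenoxy)-4-methyl-6-[(2-methylbut-3-yn-2-yl)oxy]benzoate | COC(=O)c1c(Oc2c(C=O)cc(OC)cc2OC)cc(C)cc1OC(C)(C)C#C
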